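**Retrosynthetic overview**

1. The strategy rests on the oxygen pattern of the cyclohexene ring. O3 on C3 (allylic, pseudoaxial) is cis to O4 on C4 (equatorial), whereas O4 and O5 on C5 are trans-diequatorial and carry the same (R)-2-methylbutanoyl group. A 2-methoxy-2-methyl-1,3-dioxolane bridging O3 and O4 can therefore block O4, leave O5 open and finally turn its own C2 into the acetyl group on O3.
2. Disconnections, backwards: the O4 ester; the 3-acetate/4-hydroxyl pair to the 3,4-orthoacetate; the O5 ester; the orthoester to methyl shikimate and trimethyl orthoacetate; the acyl donor to tiglic acid (asymmetric hydrogenation, then the symmetric anhydride).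
3. Ring order: the carbocycle is taken intact from (−)-shikimic acid. The only ring made is the temporary dioxolane orthoester (step 2), which is opened again in step 6. The acyl groups are placed in the order O5, O3 (revealed), O4.
4. Stereochemistry: C3, C4 and C5 come from the chiral pool, and both side-chain centres come from one catalytic hydrogenation.

Key step: step 6

Remark on the chemistry: step 3 is written with the (R)-configured ligand on the assumption that it delivers the levorotatory (R)-acid from tiglic acid; the sign of rotation decides before the acid is used, and the (S)-ligand is taken if the sense proves opposite.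

**Step 1**
Reactants: 1 (−)-shikimic acid
Product: 2 methyl shikimate
Conditions: MeOH, camphorsulfonic acid (cat.), reflux; concentrate, recrystallise
Reagents that add atoms: methanol, CO
Why: Fischer esterification of the conjugated acid in a large excess of methanol should go to completion without touching C3, C4 or C5, since no ring carbon–oxygen bond is broken.

**Step 2**
Reactants: 2 methyl shikimate; 3 trimethyl orthoacetate
Product: 4 methyl 3,4-O-(1-methoxyethylidene)shikimate (5-OH free, both epimers at the orthoester carbon)
Conditions: MeC(OMe)3 (1.3 equiv), camphorsulfonic acid (cat.), MeCN, rt; Et3N quench before concentration; Et3N-washed silica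
Reagents that add atoms: none
Why: Acid-catalysed orthoester exchange (transorthoesterification) should close the five-membered ring only across the cis-3,4-diol, because the trans-diequatorial O4/O5 pair cannot form an unstrained dioxolane and a triply bridged orthoester is geometrically impossible; the new orthoester carbon is a mixture that is destroyed in step 6.

**Step 3**
Reactants: 5 tiglic acid
Product: 6 (R)-(−)-2-methylbutanoic acid
Conditions: H2 (1.5 atm), Ru(OAc)2[(R)-H8-BINAP] (cat.), MeOH, rt; bulb-to-bulb distillation; rotation and chiral GC checked before use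
Reagents that add atoms: none
Why: Noyori asymmetric hydrogenation of an α,β-unsaturated carboxylic acid, in which the carboxylate binds to ruthenium and the chiral bisphosphine selects the alkene face, should set the C2 centre as (R) in high enantiomeric purity.

**Step 4**
Reactants: 6 (R)-(−)-2-methylbutanoic acid (two molecules)
Product: 7 (R,R)-2-methylbutanoic anhydride
Conditions: DCC (0.5 equiv), CH2Cl2, 0 °C to rt; filter off the urea; concentrate and distil at reduced pressure; enough is made for steps 5 and 7
Reagents that add atoms: none
Why: Carbodiimide dehydration through the O-acylisourea should give the symmetric anhydride under base-free conditions, so the α-centres are not exposed to enolisation or ketene formation.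

**Step 5**
Reactants: 4 methyl 3,4-O-(1-methoxyethylidene)shikimate; 7 (R,R)-2-methylbutanoic anhydride
Product: 8 methyl 3,4-O-(1-methoxyethylidene)-5-O-[(R)-2-methylbutanoyl]shikimate
Conditions: 7 (1.5 equiv), pyridine, DMAP (cat.), CH2Cl2, 0 °C to rt; NaHCO3 wash; Et3N-washed silica
Reagents that add atoms: none
Why: DMAP-catalysed acylation (nucleophilic catalysis through the acylpyridinium ion) should esterify the only free hydroxyl, O5, while the orthoester is stable to the basic medium and the liberated acid is buffered by pyridine; the low temperature limits epimerisation of the acyl α-centre.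

**Step 6**
Reactants: 8 methyl 3,4-O-(1-methoxyethylidene)-5-O-[(R)-2-methylbutanoyl]shikimate
Product: 11 methyl 3-O-acetyl-5-O-[(R)-2-methylbutanoyl]shikimate (4-OH free), via dioxolanylium ion 9 (not isolated), via hemiorthoester 10 (not isolated)
Conditions: AcOH/H2O 4:1, 0 °C to 10 °C, short contact time; repeated toluene co-evaporation below 25 °C until free of acetic acid; no base, no chromatography, used at once
Reagents that add atoms: water, O
Why: Protonation of the exocyclic methoxy group and loss of methanol give the cis-fused 2-methyl-1,3-dioxolan-2-ylium ion 9, water adds to its C2 to give hemiorthoester 10, and 10 collapses by breaking the C2–O4 bond so that the carbonyl forms on O3. The closest known reaction type is the mild acid hydrolysis of cyclic orthoesters of cis-1,2-diols on six-membered rings, which gives the axial ester and frees the equatorial hydroxyl. No ring is closed, the dioxolane made in step 2 is only opened, and no new stereocentre arises because every bond made or broken lies at the orthoester carbon, so C3, C4 and C5 keep the shikimate configuration. The selectivity needed is regiochemical, O3 against O4, and it rests on the half-chair of the bicycle, in which the C3–O bond is pseudoaxial and the C4–O bond equatorial, so that stereoelectronically assisted cleavage of the hemiorthoester expels the equatorial oxygen under kinetic control. The O5 ester cannot intercept the cation, the enoate and the esters tolerate cold dilute acid, and the brief base-free treatment should keep the acetyl group from moving on to O4.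

**Step 7**
Reactants: 11 methyl 3-O-acetyl-5-O-[(R)-2-methylbutanoyl]shikimate; 7 (R,R)-2-methylbutanoic anhydride
Product: 12 methyl (3R,4S,5R)-3-acetoxy-4,5-bis{[(2R)-2-methylbutanoyl]oxy}cyclohex-1-ene-1-carboxylate (target CNP0132712.1)
Conditions: 7 (2 equiv), trimethylsilyl trifluoromethanesulfonate (TMSOTf, cat.), CH2Cl2, −40 °C to 0 °C; aq NaHCO3 quench; chromatography
Reagents that add atoms: none
Why: Silyl triflate-catalysed acylation of an alcohol with an anhydride is fast at low temperature and needs no base, so the crowded equatorial O4 should be esterified before the neighbouring acetyl group can migrate and without enolising the acyl α-centre; the electron-poor enoate disfavours ionisation of the allylic acetate.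

**Compound list**
1 | (−)-shikimic acid, (3R,4S,5R)-3,4,5-trihydroxycyclohex-1-ene-1-carboxylic acid | O[C@@H]1[C@H](O)C=C(C(=O)O)C[C@H]1O | starting material
2 | methyl shikimate, methyl (3R,4S,5R)-3,4,5-trihydroxycyclohex-1-ene-1-carboxylate | O[C@@H]1[C@H](O)C=C(C(=O)OC)C[C@H]1O | intermediate
3 | trimethyl orthoacetate (1,1,1-trimethoxyethane) | COC(C)(OC)OC | starting material
4 | methyl 3,4-O-(1-methoxyethylidene)shikimate (cis-fused 2-methoxy-2-methyl-1,3-dioxolane on O3/O4, 5-OH free, both epimers at the orthoester carbon) | COC1(C)O[C@@H]2[C@H](O1)C=C(C(=O)OC)C[C@H]2O | intermediate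
5 | tiglic acid, (E)-2-methylbut-2-enoic acid | C/C=C(\C)C(=O)O | starting material
6 | (R)-(−)-2-methylbutanoic acid | CC[C@@H](C)C(=O)O | intermediate
7 | (R,R)-2-methylbutanoic anhydride | CC[C@@H](C)C(=O)OC(=O)[C@H](C)CC | intermediate
8 | methyl 3,4-O-(1-methoxyethylidene)-5-O-[(R)-2-methylbutanoyl]shikimate | COC1(C)O[C@@H]2[C@H](O1)C=C(C(=O)OC)C[C@H]2OC(=O)[C@H](C)CC | intermediate
9 | cis-fused 2-methyl-1,3-dioxolan-2-ylium ion on O3/O4 of methyl 5-O-[(R)-2-methylbutanoyl]shikimate | CC1=[O+][C@@H]2[C@H](O1)C=C(C(=O)OC)C[C@H]2OC(=O)[C@H](C)CC | intermediate
10 | hemiorthoester (2-hydroxy-2-methyl-1,3-dioxolane on O3/O4) of methyl 5-O-[(R)-2-methylbutanoyl]shikimate | CC1(O)O[C@@H]2[C@H](O1)C=C(C(=O)OC)C[C@H]2OC(=O)[C@H](C)CC | intermediate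
11 | methyl 3-O-acetyl-5-O-[(R)-2-methylbutanoyl]shikimate (4-OH free) | O[C@@H]1[C@H](OC(C)=O)C=C(C(=O)OC)C[C@H]1OC(=O)[C@H](C)CC | intermediate
12 | methyl (3R,4S,5R)-3-acetoxy-4,5-bis{[(2R)-2-methylbutanoyl]oxy}cyclohex-1-ene-1-carboxylate, CNP0132712.1 | CC[C@@H](C)C(=O)O[C@@H]1[C@H](OC(C)=O)C=C(C(=O)OC)C[C@H]1OC(=O)[C@H](C)CC | target

**Step count**
Total steps: 7.
Longest linear sequence: 5 steps (steps 1, 2, 5, 6, 7 from shikimic acid; equally steps 3, 4, 5, 6, 7 from tiglic acid).

**Steps most likely to fail**

Risk 1, step 6. The hemiorthoester may collapse with poor discrimination between O3 and O4 in the half-chair, or the acetyl group may shift to O4 while the acid is being removed, so that regioisomeric monoacetates are carried forward. The fallback sets out from 2 and rejoins the route at 12; it fixes the position of the acetyl group by protecting-group logic instead of by kinetic ring opening.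
- The trans-diequatorial O4/O5 pair of 2 is locked as a butane-2,3-diacetal with 2,2,3,3-tetramethoxybutane, trimethyl orthoformate and catalytic camphorsulfonic acid in boiling methanol. This should give methyl 4,5-O-[(2S,3S)-2,3-dimethoxybutane-2,3-diyl]shikimate F1, in which O3 is the only free hydroxyl.
- Acetylation with Ac2O, pyridine and catalytic DMAP should give methyl 3-O-acetyl-4,5-O-[(2S,3S)-2,3-dimethoxybutane-2,3-diyl]shikimate F2.
- Brief treatment with aqueous trifluoroacetic acid at room temperature removes the diacetal and should give methyl 3-O-acetylshikimate F3.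
- Both hydroxyls of F3 are then acylated in one operation with anhydride 7 and catalytic TMSOTf in CH2Cl2 at low temperature to give 12.

Risk 2, step 7. Esterification of the crowded O4, flanked by two esters, may be slower than the shift of the acetyl group from O3 to O4, and forcing conditions may epimerise the acyl α-centre or start elimination towards an aromatic ring. The fallback sets out from 2 and rejoins at 12; it brings in the acetyl group last, so that no migratable ester sits beside O4 while O4 is acylated.
- The diacetal F1, made from 2 as described under risk 1, is silylated on O3 with TBDPSCl and imidazole in DMF to give methyl 3-O-(tert-butyldiphenylsilyl)-4,5-O-[(2S,3S)-2,3-dimethoxybutane-2,3-diyl]shikimate F4.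
- Brief aqueous trifluoroacetic acid, which the silyl ether should survive, frees the diol to give methyl 3-O-(tert-butyldiphenylsilyl)shikimate F5.
- Excess 7 with pyridine and catalytic DMAP should give methyl 3-O-(tert-butyldiphenylsilyl)-4,5-di-O-[(R)-2-methylbutanoyl]shikimate F6.
- HF·pyridine in THF removes the silyl group under non-basic conditions to give methyl 4,5-di-O-[(R)-2-methylbutanoyl]shikimate F7.
- Immediate acetylation with Ac2O, pyridine and catalytic DMAP at 0 °C, which is much faster than migration of the branched acyl group, gives 12.

Risk 3, step 3. Incomplete discrimination of the alkene faces leaves some (S)-acid. Because two acyl groups are installed, this is amplified into diastereomers of 8, 11 and 12 that differ only at a remote side-chain centre and are hard to remove by chromatography. The fallback sets out from 6 of insufficient enantiomeric purity and returns at 6; it replaces reliance on catalyst selectivity by purification of a covalent diastereomer.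
- The acid is converted into its mixed pivalic anhydride (pivaloyl chloride, Et3N, THF, −20 °C) and coupled with lithiated (R)-4-benzyloxazolidin-2-one to give (R)-4-benzyl-3-[(R)-2-methylbutanoyl]oxazolidin-2-one F8.
- The minor diastereomer is removed from F8 by chromatography or crystallisation.
- LiOH/H2O2 in aqueous THF at 0 °C cleaves the imide and returns stereochemically homogeneous 6 together with the recoverable auxiliary.

**Further compounds**
F1 | step 6 | methyl 4,5-O-[(2S,3S)-2,3-dimethoxybutane-2,3-diyl]shikimate | CO[C@@]1(C)O[C@@H]2[C@H](O)C=C(C(=O)OC)C[C@H]2O[C@]1(C)OC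
F2 | step 6 | methyl 3-O-acetyl-4,5-O-[(2S,3S)-2,3-dimethoxybutane-2,3-diyl]shikimate | CO[C@@]1(C)O[C@@H]2[C@H](OC(C)=O)C=C(C(=O)OC)C[C@H]2O[C@]1(C)OC
F3 | step 6 | methyl 3-O-acetylshikimate | O[C@@H]1[C@H](OC(C)=O)C=C(C(=O)OC)C[C@H]1O
F4 | step 7 | methyl 3-O-(tert-butyldiphenylsilyl)-4,5-O-[(2S,3S)-2,3-dimethoxybutane-2,3-diyl]shikimate | CO[C@@]1(C)O[C@@H]2[C@H](O[Si](c3ccccc3)(c3ccccc3)C(C)(C)C)C=C(C(=O)OC)C[C@H]2O[C@]1(C)OC
F5 | step 7 | methyl 3-O-(tert-butyldiphenylsilyl)shikimate | O[C@@H]1[C@H](O[Si](c2ccccc2)(c2ccccc2)C(C)(C)C)C=C(C(=O)OC)C[C@H]1O
F6 | step 7 | methyl 3-O-(tert-butyldiphenylsilyl)-4,5-di-O-[(R)-2-methylbutanoyl]shikimate | CC[C@@H](C)C(=O)O[C@@H]1[C@H](O[Si](c2ccccc2)(c2ccccc2)C(C)(C)C)C=C(C(=O)OC)C[C@H]1OC(=O)[C@H](C)CC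
F7 | step 7 | methyl 4,5-di-O-[(R)-2-methylbutanoyl]shikimate | CC[C@@H](C)C(=O)O[C@@H]1[C@H](O)C=C(C(=O)OC)C[C@H]1OC(=O)[C@H](C)CC
F8 | step 3 | (R)-4-benzyl-3-[(R)-2-methylbutanoyl]oxazolidin-2-one | CC[C@@H](C)C(=O)N1[C@H](Cc2ccccc2)COC1=O
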